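**Plan**

Numbering: ring carbons C1–C10, lactone carbons C11–C13, ester carbon C14 on C10, methyl C15 on C4. Retrosynthesis cuts the C8 ester first, then the C6–C7 bond together with the O–C12 lactone bond, then C9–C10, C7–C11 and C1=C10.
Enabling feature: C6–C7 is the bond shared by the ten-membered carbocycle and the γ-lactone. The carbinol carbon C6 (next to the C4–C5 oxirane) and C7, allylic to the C11=C13 methylene that carries the C12 carbonyl, are the retron of a 2-(alkoxycarbonyl)allyl-metal addition to a C6 aldehyde.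
Forward: the oxirane is made first (step 1). The open chain is joined in the order C1=C10 (Wittig), C9–C10 (nickel/chromium coupling), C7–C11 (Morita–Baylis–Hillman). The carbocycle and the lactone then close in one chromium-mediated operation, and the epoxy ester is attached last.
Stereochemistry: C4/C5 and the side-chain oxirane come from Sharpless epoxidations, C8 from (R)-but-3-ene-1,2-diol, C9 from a Felkin–Anh addition, the C1=C10 geometry from a Z-iodoenoate coupled with retention, and C6/C7 from the key step under macrocyclic control.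

Key step: step 14

Remark: CIP letters at C7 and C8 change in some intermediates only because neighbouring substituents change priority; the spatial arrangement, once set, is that of the target throughout.

**Route**

Step 1
Reactants: 1 geraniol
Product: 2 [(2R,3R)-3-methyl-3-(4-methylpent-3-en-1-yl)oxiran-2-yl]methanol
Conditions: Ti(OiPr)4 (5 mol %), D-(−)-diethyl tartrate (7 mol %), t-BuOOH, 4 Å sieves, CH2Cl2, −20 °C
Reagents that add atoms: tert-butyl hydroperoxide, CC(C)(C)OO
Why: Sharpless asymmetric epoxidation of the allylic alcohol, in which the D-(−)-tartrate complex should deliver oxygen to the face that gives the (2R,3R)-oxirane, the future trans C4–C5 epoxide.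

Step 2
Reactants: 2 [(2R,3R)-3-methyl-3-(4-methylpent-3-en-1-yl)oxiran-2-yl]methanol
Product: 3 (2R,3R)-3-{[(4-methoxybenzyl)oxy]methyl}-2-methyl-2-(4-methylpent-3-en-1-yl)oxirane
Conditions: NaH, 4-methoxybenzyl chloride, Bu4NI (cat.), THF/DMF, 0 °C → rt
Reagents that add atoms: 4-methoxybenzyl chloride, COc1ccc(CCl)cc1
Why: Williamson etherification, in which the epoxy alkoxide should be alkylated in aprotic medium faster than it undergoes Payne rearrangement, giving an ether that can later be removed oxidatively beside silyl ethers and an allylic bromide.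

Step 3
Reactants: 3 (2R,3R)-3-{[(4-methoxybenzyl)oxy]methyl}-2-methyl-2-(4-methylpent-3-en-1-yl)oxirane
Product: 5 3-[(2R,3R)-3-{[(4-methoxybenzyl)oxy]methyl}-2-methyloxiran-2-yl]propanal, via secondary ozonide 4 (not isolated)
Conditions: O3, CH2Cl2, −78 °C; then PPh3, −78 °C → rt
Reagents that add atoms: ozone, [O-][O+]=O
Why: Ozonolysis with reductive work-up, in which the electron-rich trisubstituted olefin should be cleaved at −78 °C before the anisyl ring or the oxirane reacts, giving the C1 aldehyde.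

Step 4
Reactants: 5 3-[(2R,3R)-3-{[(4-methoxybenzyl)oxy]methyl}-2-methyloxiran-2-yl]propanal; 6 methyl (triphenylphosphoranylidene)acetate
Product: 8 methyl (2Z)-2-iodo-5-[(2R,3R)-3-{[(4-methoxybenzyl)oxy]methyl}-2-methyloxiran-2-yl]pent-2-enoate, via iodo ylide 7 (not isolated)
Conditions: 6, N-iodosuccinimide, MeCN, −20 °C; then 5, rt
Reagents that add atoms: N-iodosuccinimide, O=C1CCC(=O)N1I; methyl (triphenylphosphoranylidene)acetate, COC(=O)C=P(c1ccccc1)(c1ccccc1)c1ccccc1
Why: Wittig olefination with the iodo ylide made in the flask, in which the stabilised ylide should place the ester trans to the alkyl chain so that iodine ends cis to C2 (Z), the geometry needed for the ring-cis C1=C10 bond.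

Step 5
Reactants: 9 (2R)-but-3-ene-1,2-diol
Product: 10 (2R)-1,2-bis[(triethylsilyl)oxy]but-3-ene
Conditions: Et3SiCl (2.3 equiv), imidazole, DMAP (cat.), CH2Cl2, 0 °C → rt
Reagents that add atoms: chlorotriethylsilane, CC[Si](Cl)(CC)CC
Why: Standard silylation of both hydroxyl groups, which leaves the stereocentre (the future C8) untouched.

Step 6
Reactants: 10 (2R)-1,2-bis[(triethylsilyl)oxy]but-3-ene
Product: 12 (2S)-2,3-bis[(triethylsilyl)oxy]propanal, via secondary ozonide 11 (not isolated)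
Conditions: O3, CH2Cl2, −78 °C; then PPh3, −78 °C → rt
Reagents that add atoms: ozone, [O-][O+]=O
Why: Ozonolysis of the vinyl group with neutral reductive work-up should give the α-silyloxy aldehyde without epimerisation (the letter changes from R to S by priority only).

Step 7
Reactants: 8 methyl (2Z)-2-iodo-5-[(2R,3R)-3-{[(4-methoxybenzyl)oxy]methyl}-2-methyloxiran-2-yl]pent-2-enoate; 12 (2S)-2,3-bis[(triethylsilyl)oxy]propanal
Product: 14 methyl (2E,3R,4S)-3-hydroxy-2-{3-[(2R,3R)-3-{[(4-methoxybenzyl)oxy]methyl}-2-methyloxiran-2-yl]propylidene}-4,5-bis[(triethylsilyl)oxy]pentanoate, via alkenylchromium dichloride 13 (not isolated)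
Conditions: CrCl2 (4 equiv), NiCl2 (2 mol %), DMSO/THF, rt
Reagents that add atoms: none
Why: Nozaki–Hiyama–Kishi coupling, in which zerovalent nickel inserts into the C–I bond, the alkenyl group passes to chromium with retention of geometry (C9 ends cis to C2), and addition to the α-silyloxy aldehyde on its Felkin–Anh face should set C9 anti to the C8 oxygen.

Step 8
Reactants: 14 methyl (2E,3R,4S)-3-hydroxy-2-{3-[(2R,3R)-3-{[(4-methoxybenzyl)oxy]methyl}-2-methyloxiran-2-yl]propylidene}-4,5-bis[(triethylsilyl)oxy]pentanoate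
Product: 15 methyl (2E,3R,4S)-3-[(tert-butyldimethylsilyl)oxy]-2-{3-[(2R,3R)-3-{[(4-methoxybenzyl)oxy]methyl}-2-methyloxiran-2-yl]propylidene}-4,5-bis[(triethylsilyl)oxy]pentanoate
Conditions: TBSOTf, 2,6-lutidine, CH2Cl2, −78 °C
Reagents that add atoms: tert-butyldimethylsilyl trifluoromethanesulfonate, CC(C)(C)[Si](C)(C)OS(=O)(=O)C(F)(F)F
Why: Silylation of the hindered allylic alcohol with the silyl triflate under buffered low-temperature conditions should spare the oxirane and differentiate O9 (TBS) from O8 (TES).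

Step 9
Reactants: 15 methyl (2E,3R,4S)-3-[(tert-butyldimethylsilyl)oxy]-2-{3-[(2R,3R)-3-{[(4-methoxybenzyl)oxy]methyl}-2-methyloxiran-2-yl]propylidene}-4,5-bis[(triethylsilyl)oxy]pentanoate
Product: 16 methyl (2E,3R,4R)-3-[(tert-butyldimethylsilyl)oxy]-2-{3-[(2R,3R)-3-{[(4-methoxybenzyl)oxy]methyl}-2-methyloxiran-2-yl]propylidene}-5-oxo-4-[(triethylsilyl)oxy]pentanoate
Conditions: (COCl)2, DMSO, CH2Cl2, −78 → −40 °C; then Et3N, −78 → 0 °C
Reagents that add atoms: none
Why: Swern oxidation applied directly to the silyl ether, in which the primary triethylsilyl ether should be cleaved and oxidised to the C7 aldehyde while the secondary TES and TBS ethers stay and C8 is not epimerised at low temperature.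

Step 10
Reactants: 16 methyl (2E,3R,4R)-3-[(tert-butyldimethylsilyl)oxy]-2-{3-[(2R,3R)-3-{[(4-methoxybenzyl)oxy]methyl}-2-methyloxiran-2-yl]propylidene}-5-oxo-4-[(triethylsilyl)oxy]pentanoate; 17 methyl acrylate
Product: 18 dimethyl (4S,5R,6E)-5-[(tert-butyldimethylsilyl)oxy]-3-hydroxy-6-{3-[(2R,3R)-3-{[(4-methoxybenzyl)oxy]methyl}-2-methyloxiran-2-yl]propylidene}-2-methylidene-4-[(triethylsilyl)oxy]heptanedioate (both C3 epimers)
Conditions: 17 (neat, 15 equiv), DABCO (1 equiv), rt
Reagents that add atoms: methyl acrylate, C=CC(=O)OC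
Why: Morita–Baylis–Hillman reaction of an activated α-alkoxy aldehyde, in which the new carbinol centre (C7) needs no control because it becomes sp2 in step 11.

Step 11
Reactants: 18 dimethyl (4S,5R,6E)-5-[(tert-butyldimethylsilyl)oxy]-3-hydroxy-6-{3-[(2R,3R)-3-{[(4-methoxybenzyl)oxy]methyl}-2-methyloxiran-2-yl]propylidene}-2-methylidene-4-[(triethylsilyl)oxy]heptanedioate
Product: 19 dimethyl (2Z,4S,5R,6E)-2-(bromomethyl)-5-[(tert-butyldimethylsilyl)oxy]-6-{3-[(2R,3R)-3-{[(4-methoxybenzyl)oxy]methyl}-2-methyloxiran-2-yl]propylidene}-4-[(triethylsilyl)oxy]hept-2-enedioate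
Conditions: N-bromosuccinimide, Me2S, CH2Cl2, 0 °C → rt
Reagents that add atoms: N-bromosuccinimide, O=C1CCC(=O)N1Br
Why: Corey–Kim-type bromination of the Baylis–Hillman alcohol with allylic transposition (SN2′) should give the thermodynamically preferred (Z)-2-(bromomethyl)enoate under non-acidic conditions that spare the oxirane.

Step 12
Reactants: 19 dimethyl (2Z,4S,5R,6E)-2-(bromomethyl)-5-[(tert-butyldimethylsilyl)oxy]-6-{3-[(2R,3R)-3-{[(4-methoxybenzyl)oxy]methyl}-2-methyloxiran-2-yl]propylidene}-4-[(triethylsilyl)oxy]hept-2-enedioate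
Product: 20 dimethyl (2Z,4S,5R,6E)-2-(bromomethyl)-5-[(tert-butyldimethylsilyl)oxy]-6-{3-[(2R,3R)-3-(hydroxymethyl)-2-methyloxiran-2-yl]propylidene}-4-[(triethylsilyl)oxy]hept-2-enedioate
Conditions: DDQ, CH2Cl2/pH 7 buffer, 0 °C
Reagents that add atoms: none
Why: Oxidative cleavage of the 4-methoxybenzyl ether under neutral conditions, which the allylic bromide, both silyl ethers and the oxirane should tolerate.

Step 13
Reactants: 20 dimethyl (2Z,4S,5R,6E)-2-(bromomethyl)-5-[(tert-butyldimethylsilyl)oxy]-6-{3-[(2R,3R)-3-(hydroxymethyl)-2-methyloxiran-2-yl]propylidene}-4-[(triethylsilyl)oxy]hept-2-enedioate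
Product: 21 dimethyl (2Z,4S,5R,6E)-2-(bromomethyl)-5-[(tert-butyldimethylsilyl)oxy]-6-{3-[(2R,3S)-3-formyl-2-methyloxiran-2-yl]propylidene}-4-[(triethylsilyl)oxy]hept-2-enedioate
Conditions: Dess–Martin periodinane, NaHCO3, CH2Cl2, 0 °C → rt
Reagents that add atoms: none
Why: Dess–Martin oxidation of the primary epoxy alcohol under buffered conditions should give the C6 epoxy aldehyde without epimerisation at C5 and without touching the allylic bromide.

Step 14
Reactants: 21 dimethyl (2Z,4S,5R,6E)-2-(bromomethyl)-5-[(tert-butyldimethylsilyl)oxy]-6-{3-[(2R,3S)-3-formyl-2-methyloxiran-2-yl]propylidene}-4-[(triethylsilyl)oxy]hept-2-enedioate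
Product: 24 methyl (1S,2R,4R,7E,9R,10S,11S)-9-[(tert-butyldimethylsilyl)oxy]-4-methyl-12-methylidene-13-oxo-10-[(triethylsilyl)oxy]-3,14-dioxatricyclo[9.3.0.0(2,4)]tetradec-7-ene-8-carboxylate, via allylchromium dichloride 22 (not isolated), via cyclised chromium alkoxide 23 (not isolated)
Conditions: CrCl2 (8 equiv), THF, 0.003 M, 21 added over 10 h, rt; then 45 °C
Reagents that add atoms: none
Why: Two equivalents of CrCl2 reduce the allylic bromide to the allyl species of trivalent chromium 22, whose γ-carbon C7 adds to the C6 aldehyde through a chair-like six-membered transition state (Nozaki–Hiyama–Kishi allylation), and the chromium alkoxide 23 then acylates itself with the neighbouring C12 methyl ester. The closest known reaction type is the CrCl2-mediated macrocyclisation of ω-formyl 2-(bromomethyl)-2-enoates to ten-membered α-methylene-γ-butyrolactones of the germacranolide class. The carbocycle closes by a 10-exo-trig attack on the carbonyl with SE2′ transposition of the allyl unit (C11=C13 ends exocyclic), and the lactone by 5-exo-trig acyl substitution at C12. C6 and C7 are set together: the allylchromium can equilibrate to the geometry that puts both ring branches (C5 and C8) equatorial in the chair, which gives the 6,7-anti relationship of the trans-fused lactone, and the ring-cis C1=C10 olefin with the trans C4–C5 oxirane should let the tether span these positions only when C7 attacks the Si face of the aldehyde with the oxirane oxygen on the periphery, that is macrocyclic control, which is anti-Felkin with respect to C5. The step needs ring closure to win over oligomerisation and carbonyl addition to win over elimination or oxirane opening; high dilution with slow addition, the turn imposed by the cis olefin, the silyl (not acyl) oxygen at C8 that resists 1,4-elimination from 22, and the aldehyde selectivity of allylchromium reagents should secure this.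

Step 15
Reactants: 24 methyl (1S,2R,4R,7E,9R,10S,11S)-9-[(tert-butyldimethylsilyl)oxy]-4-methyl-12-methylidene-13-oxo-10-[(triethylsilyl)oxy]-3,14-dioxatricyclo[9.3.0.0(2,4)]tetradec-7-ene-8-carboxylate
Product: 25 methyl (1S,2R,4R,7E,9R,10S,11R)-9-[(tert-butyldimethylsilyl)oxy]-10-hydroxy-4-methyl-12-methylidene-13-oxo-3,14-dioxatricyclo[9.3.0.0(2,4)]tetradec-7-ene-8-carboxylate
Conditions: HF·pyridine, pyridine, THF, 0 °C
Reagents that add atoms: none
Why: Selective desilylation, in which the secondary triethylsilyl ether should be cleaved much faster than the TBS ether, freeing only O8.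

Step 16
Reactants: 26 (2E)-2-methylbut-2-en-1-ol
Product: 27 [(2R,3R)-2,3-dimethyloxiran-2-yl]methanol
Conditions: Ti(OiPr)4 (10 mol %), D-(−)-diethyl tartrate (12 mol %), t-BuOOH, 4 Å sieves, CH2Cl2, −20 °C
Reagents that add atoms: tert-butyl hydroperoxide, CC(C)(C)OO
Why: Sharpless asymmetric epoxidation, in which the D-(−)-tartrate complex should give the (2R,3R)-epoxy alcohol with the two methyl groups cis, as the E-olefin dictates.

Step 17
Reactants: 27 [(2R,3R)-2,3-dimethyloxiran-2-yl]methanol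
Product: 28 (2S,3R)-2,3-dimethyloxirane-2-carboxylic acid
Conditions: RuCl3 (2 mol %), NaIO4 (3 equiv), MeCN/CCl4/H2O, rt
Reagents that add atoms: water, O
Why: Catalytic RuO4 oxidation of the primary alcohol to the carboxylic acid, which should leave the oxirane intact (the letter at C2 changes to S by priority only).

Step 18
Reactants: 25 methyl (1S,2R,4R,7E,9R,10S,11R)-9-[(tert-butyldimethylsilyl)oxy]-10-hydroxy-4-methyl-12-methylidene-13-oxo-3,14-dioxatricyclo[9.3.0.0(2,4)]tetradec-7-ene-8-carboxylate; 28 (2S,3R)-2,3-dimethyloxirane-2-carboxylic acid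
Product: 30 methyl (1S,2R,4R,7E,9R,10S,11S)-9-[(tert-butyldimethylsilyl)oxy]-10-{[(2S,3R)-2,3-dimethyloxirane-2-carbonyl]oxy}-4-methyl-12-methylidene-13-oxo-3,14-dioxatricyclo[9.3.0.0(2,4)]tetradec-7-ene-8-carboxylate, via mixed anhydride 29 (not isolated)
Conditions: 28, 2,4,6-trichlorobenzoyl chloride, Et3N, THF, rt; then 25, DMAP, toluene, rt
Reagents that add atoms: none
Why: Yamaguchi esterification, in which the mixed anhydride should transfer the hindered epoxy acyl group to the free C8 hydroxyl without racemisation, since the acid has no α-hydrogen.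

Step 19
Reactants: 30 methyl (1S,2R,4R,7E,9R,10S,11S)-9-[(tert-butyldimethylsilyl)oxy]-10-{[(2S,3R)-2,3-dimethyloxirane-2-carbonyl]oxy}-4-methyl-12-methylidene-13-oxo-3,14-dioxatricyclo[9.3.0.0(2,4)]tetradec-7-ene-8-carboxylate
Product: 31 methyl (1S,2R,4R,7E,9R,10S,11R)-10-{[(2S,3R)-2,3-dimethyloxirane-2-carbonyl]oxy}-9-hydroxy-4-methyl-12-methylidene-13-oxo-3,14-dioxatricyclo[9.3.0.0(2,4)]tetradec-7-ene-8-carboxylate (target)
Conditions: HF·pyridine, THF, 0 °C → rt
Reagents that add atoms: none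
Why: Desilylation of the TBS ether under mildly acidic fluoride conditions should free the C9 hydroxyl without 8→9 acyl migration or conjugate addition to the α-methylene lactone.

**Compound list**

1 | geraniol, (2E)-3,7-dimethylocta-2,6-dien-1-ol | CC(C)=CCC/C(C)=C/CO | starting material
2 | [(2R,3R)-3-methyl-3-(4-methylpent-3-en-1-yl)oxiran-2-yl]methanol | CC(C)=CCC[C@@]1(C)O[C@@H]1CO | intermediate
3 | (2R,3R)-3-{[(4-methoxybenzyl)oxy]methyl}-2-methyl-2-(4-methylpent-3-en-1-yl)oxirane | CC(C)=CCC[C@@]1(C)O[C@@H]1COCc1ccc(OC)cc1 | intermediate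
4 | secondary ozonide of 3, 3-{2-[(2R,3R)-3-{[(4-methoxybenzyl)oxy]methyl}-2-methyloxiran-2-yl]ethyl}-5,5-dimethyl-1,2,4-trioxolane | CC1(C)OOC(CC[C@@]2(C)O[C@@H]2COCc2ccc(OC)cc2)O1 | intermediate
5 | 3-[(2R,3R)-3-{[(4-methoxybenzyl)oxy]methyl}-2-methyloxiran-2-yl]propanal | O=CCC[C@@]1(C)O[C@@H]1COCc1ccc(OC)cc1 | intermediate
6 | methyl (triphenylphosphoranylidene)acetate | COC(=O)C=P(c1ccccc1)(c1ccccc1)c1ccccc1 | starting material
7 | methyl iodo(triphenylphosphoranylidene)acetate (iodo ylide) | COC(=O)C(I)=P(c1ccccc1)(c1ccccc1)c1ccccc1 | intermediate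
8 | methyl (2Z)-2-iodo-5-[(2R,3R)-3-{[(4-methoxybenzyl)oxy]methyl}-2-methyloxiran-2-yl]pent-2-enoate | COC(=O)/C(I)=C/CC[C@@]1(C)O[C@@H]1COCc1ccc(OC)cc1 | intermediate
9 | (2R)-but-3-ene-1,2-diol | OC[C@H](O)C=C | starting material
10 | (2R)-1,2-bis[(triethylsilyl)oxy]but-3-ene | CC[Si](CC)(CC)OC[C@H](O[Si](CC)(CC)CC)C=C | intermediate
11 | secondary ozonide of 10, 3-{(1S)-1,2-bis[(triethylsilyl)oxy]ethyl}-1,2,4-trioxolane | CC[Si](CC)(CC)OC[C@H](O[Si](CC)(CC)CC)C1OCOO1 | intermediate
12 | (2S)-2,3-bis[(triethylsilyl)oxy]propanal | CC[Si](CC)(CC)OC[C@H](O[Si](CC)(CC)CC)C=O | intermediate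
13 | alkenylchromium dichloride from 8 (CrCl2 in place of iodine, olefin geometry retained) | COC(=O)/C([Cr](Cl)Cl)=C/CC[C@@]1(C)O[C@@H]1COCc1ccc(OC)cc1 | intermediate
14 | methyl (2E,3R,4S)-3-hydroxy-2-{3-[(2R,3R)-3-{[(4-methoxybenzyl)oxy]methyl}-2-methyloxiran-2-yl]propylidene}-4,5-bis[(triethylsilyl)oxy]pentanoate | CC[Si](CC)(CC)OC[C@H](O[Si](CC)(CC)CC)[C@H](O)/C(C(=O)OC)=C\CC[C@@]1(C)O[C@@H]1COCc1ccc(OC)cc1 | intermediate
15 | methyl (2E,3R,4S)-3-[(tert-butyldimethylsilyl)oxy]-2-{3-[(2R,3R)-3-{[(4-methoxybenzyl)oxy]methyl}-2-methyloxiran-2-yl]propylidene}-4,5-bis[(triethylsilyl)oxy]pentanoate | CC[Si](CC)(CC)OC[C@H](O[Si](CC)(CC)CC)[C@H](O[Si](C)(C)C(C)(C)C)/C(C(=O)OC)=C\CC[C@@]1(C)O[C@@H]1COCc1ccc(OC)cc1 | intermediate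
16 | methyl (2E,3R,4R)-3-[(tert-butyldimethylsilyl)oxy]-2-{3-[(2R,3R)-3-{[(4-methoxybenzyl)oxy]methyl}-2-methyloxiran-2-yl]propylidene}-5-oxo-4-[(triethylsilyl)oxy]pentanoate | O=C[C@H](O[Si](CC)(CC)CC)[C@H](O[Si](C)(C)C(C)(C)C)/C(C(=O)OC)=C\CC[C@@]1(C)O[C@@H]1COCc1ccc(OC)cc1 | intermediate
17 | methyl acrylate | C=CC(=O)OC | starting material
18 | dimethyl (4S,5R,6E)-5-[(tert-butyldimethylsilyl)oxy]-3-hydroxy-6-{3-[(2R,3R)-3-{[(4-methoxybenzyl)oxy]methyl}-2-methyloxiran-2-yl]propylidene}-2-methylidene-4-[(triethylsilyl)oxy]heptanedioate, both C3 epimers | C=C(C(=O)OC)C(O)[C@H](O[Si](CC)(CC)CC)[C@H](O[Si](C)(C)C(C)(C)C)/C(C(=O)OC)=C\CC[C@@]1(C)O[C@@H]1COCc1ccc(OC)cc1 | intermediate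
19 | dimethyl (2Z,4S,5R,6E)-2-(bromomethyl)-5-[(tert-butyldimethylsilyl)oxy]-6-{3-[(2R,3R)-3-{[(4-methoxybenzyl)oxy]methyl}-2-methyloxiran-2-yl]propylidene}-4-[(triethylsilyl)oxy]hept-2-enedioate | BrC/C(C(=O)OC)=C\[C@H](O[Si](CC)(CC)CC)[C@H](O[Si](C)(C)C(C)(C)C)/C(C(=O)OC)=C\CC[C@@]1(C)O[C@@H]1COCc1ccc(OC)cc1 | intermediate
20 | dimethyl (2Z,4S,5R,6E)-2-(bromomethyl)-5-[(tert-butyldimethylsilyl)oxy]-6-{3-[(2R,3R)-3-(hydroxymethyl)-2-methyloxiran-2-yl]propylidene}-4-[(triethylsilyl)oxy]hept-2-enedioate | BrC/C(C(=O)OC)=C\[C@H](O[Si](CC)(CC)CC)[C@H](O[Si](C)(C)C(C)(C)C)/C(C(=O)OC)=C\CC[C@@]1(C)O[C@@H]1CO | intermediate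
21 | dimethyl (2Z,4S,5R,6E)-2-(bromomethyl)-5-[(tert-butyldimethylsilyl)oxy]-6-{3-[(2R,3S)-3-formyl-2-methyloxiran-2-yl]propylidene}-4-[(triethylsilyl)oxy]hept-2-enedioate | BrC/C(C(=O)OC)=C\[C@H](O[Si](CC)(CC)CC)[C@H](O[Si](C)(C)C(C)(C)C)/C(C(=O)OC)=C\CC[C@@]1(C)O[C@@H]1C=O | intermediate
22 | allylchromium dichloride from 21 (CrCl2 in place of bromine, C7=C11 geometry mobile) | Cl[Cr](Cl)CC(C(=O)OC)=C[C@H](O[Si](CC)(CC)CC)[C@H](O[Si](C)(C)C(C)(C)C)/C(C(=O)OC)=C\CC[C@@]1(C)O[C@@H]1C=O | intermediate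
23 | dichlorochromium alkoxide of the cyclised C6 hydroxy ester (C6–C7 bond formed, ten-membered ring closed, C12 still a methyl ester) | C=C(C(=O)OC)[C@@H]1[C@H](O[Si](CC)(CC)CC)[C@H](O[Si](C)(C)C(C)(C)C)/C(C(=O)OC)=C\CC[C@@]2(C)O[C@@H]2[C@H]1O[Cr](Cl)Cl | intermediate
24 | methyl (1S,2R,4R,7E,9R,10S,11S)-9-[(tert-butyldimethylsilyl)oxy]-4-methyl-12-methylidene-13-oxo-10-[(triethylsilyl)oxy]-3,14-dioxatricyclo[9.3.0.0(2,4)]tetradec-7-ene-8-carboxylate | C=C1C(=O)O[C@H]2[C@H]1[C@H](O[Si](CC)(CC)CC)[C@H](O[Si](C)(C)C(C)(C)C)/C(C(=O)OC)=C\CC[C@@]1(C)O[C@H]21 | intermediate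
25 | methyl (1S,2R,4R,7E,9R,10S,11R)-9-[(tert-butyldimethylsilyl)oxy]-10-hydroxy-4-methyl-12-methylidene-13-oxo-3,14-dioxatricyclo[9.3.0.0(2,4)]tetradec-7-ene-8-carboxylate | C=C1C(=O)O[C@H]2[C@H]1[C@H](O)[C@H](O[Si](C)(C)C(C)(C)C)/C(C(=O)OC)=C\CC[C@@]1(C)O[C@H]21 | intermediate
26 | (2E)-2-methylbut-2-en-1-ol (tiglyl alcohol) | C/C=C(\C)CO | starting material
27 | [(2R,3R)-2,3-dimethyloxiran-2-yl]methanol | OC[C@@]1(C)O[C@@H]1C | intermediate
28 | (2S,3R)-2,3-dimethyloxirane-2-carboxylic acid | OC(=O)[C@@]1(C)O[C@@H]1C | intermediate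
29 | (2S,3R)-2,3-dimethyloxirane-2-carboxylic 2,4,6-trichlorobenzoic anhydride | O=C(OC(=O)c1c(Cl)cc(Cl)cc1Cl)[C@@]1(C)O[C@@H]1C | intermediate
30 | methyl (1S,2R,4R,7E,9R,10S,11S)-9-[(tert-butyldimethylsilyl)oxy]-10-{[(2S,3R)-2,3-dimethyloxirane-2-carbonyl]oxy}-4-methyl-12-methylidene-13-oxo-3,14-dioxatricyclo[9.3.0.0(2,4)]tetradec-7-ene-8-carboxylate | C=C1C(=O)O[C@H]2[C@H]1[C@H](OC(=O)[C@@]1(C)O[C@@H]1C)[C@H](O[Si](C)(C)C(C)(C)C)/C(C(=O)OC)=C\CC[C@@]1(C)O[C@H]21 | intermediate
31 | methyl (1S,2R,4R,7E,9R,10S,11R)-10-{[(2S,3R)-2,3-dimethyloxirane-2-carbonyl]oxy}-9-hydroxy-4-methyl-12-methylidene-13-oxo-3,14-dioxatricyclo[9.3.0.0(2,4)]tetradec-7-ene-8-carboxylate | C=C1C(=O)O[C@H]2[C@H]1[C@H](OC(=O)[C@@]1(C)O[C@@H]1C)[C@H](O)/C(C(=O)OC)=C\CC[C@@]1(C)O[C@H]21 | target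

**Count and risks**

Total step count: 19. Longest linear sequence: 15 steps (steps 1–4, 7–15, 18, 19, from geraniol).

Steps most likely to fail:

1. Step 14. The allylchromium may add to the Felkin face of the epoxy aldehyde (control by C5 overriding the macrocycle) while keeping its facial sense at C7, which would give the cis-fused C6 epimer. The fallback sets out from 21 and comes back at 24, and corrects C6 by inversion instead of by direct facial control. The cyclisation product is then the cis-fused C6-epimeric macrolactone F1. Its lactone would be opened with LiOH (THF/H2O, 0 °C) to the seco hydroxy acid F2. Mitsunobu lactonisation of F2 (PPh3, DIAD, THF, high dilution) should close the lactone with SN2 inversion at C6 and give 24.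

2. Step 7. The olefin geometry may be lost through an oxygen-bound chromium allenolate, and the Felkin–Anh selectivity at C9 may be incomplete. The fallback sets out from 5 and comes back at 14, and builds the enoate from an alkyne by additions of fixed stereochemical course. Ohira–Bestmann homologation of 5 (dimethyl (1-diazo-2-oxopropyl)phosphonate, K2CO3, MeOH) would give the terminal alkyne F3. Its lithium acetylide (n-BuLi, THF, −78 °C) would add to 12 on the Felkin–Anh face to give the propargylic alcohol F4. Syn-hydrostannation catalysed by Pd(PPh3)2Cl2 with Bu3SnH, tin going to the carbon next to the carbinol, would give the (E)-alkenylstannane F5. Iododestannylation (I2, CH2Cl2, 0 °C) would give the alkenyl iodide F6 with retention. Methoxycarbonylation of F6 (Pd(PPh3)4, CO, MeOH, Et3N, 50 °C) should then give 14 with C9 cis to C2.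

3. Step 10. The reaction may be slow, with epimerisation at C8 or β-elimination of the C9 silyloxy group during long exposure of aldehyde 16 to the amine. The fallback sets out from 16 and comes back at 18, and replaces amine catalysis by a preformed vinyl-metal nucleophile (vinylalumination). The [1-(methoxycarbonyl)vinyl]aluminium reagent, made separately from methyl propiolate and i-Bu2AlH with N-methylmorpholine N-oxide in THF, would add to 16 at 0 °C within about an hour and should give 18 directly. No new compound arises (F0).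

**Further compounds**

F1 | step 14 | C1 epimer of 24 (cis-fused lactone), methyl (1R,2R,4R,7E,9R,10S,11S)-9-[(tert-butyldimethylsilyl)oxy]-4-methyl-12-methylidene-13-oxo-10-[(triethylsilyl)oxy]-3,14-dioxatricyclo[9.3.0.0(2,4)]tetradec-7-ene-8-carboxylate | C=C1C(=O)O[C@@H]2[C@H]1[C@H](O[Si](CC)(CC)CC)[C@H](O[Si](C)(C)C(C)(C)C)/C(C(=O)OC)=C\CC[C@@]1(C)O[C@H]21
F2 | step 14 | seco hydroxy acid of F1 (ten-membered ring, free C6 hydroxyl, C12 acrylic acid, C14 methyl ester kept) | C=C(C(=O)O)[C@@H]1[C@H](O[Si](CC)(CC)CC)[C@H](O[Si](C)(C)C(C)(C)C)/C(C(=O)OC)=C\CC[C@@]2(C)O[C@@H]2[C@@H]1O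
F3 | step 7 | (2R,3R)-2-(but-3-yn-1-yl)-3-{[(4-methoxybenzyl)oxy]methyl}-2-methyloxirane | C#CCC[C@@]1(C)O[C@@H]1COCc1ccc(OC)cc1
F4 | step 7 | (2S,3R)-7-[(2R,3R)-3-{[(4-methoxybenzyl)oxy]methyl}-2-methyloxiran-2-yl]-1,2-bis[(triethylsilyl)oxy]hept-4-yn-3-ol | CC[Si](CC)(CC)OC[C@H](O[Si](CC)(CC)CC)[C@H](O)C#CCC[C@@]1(C)O[C@@H]1COCc1ccc(OC)cc1
F5 | step 7 | (2S,3S,4E)-7-[(2R,3R)-3-{[(4-methoxybenzyl)oxy]methyl}-2-methyloxiran-2-yl]-4-(tributylstannyl)-1,2-bis[(triethylsilyl)oxy]hept-4-en-3-ol | CC[Si](CC)(CC)OC[C@H](O[Si](CC)(CC)CC)[C@H](O)/C([Sn](CCCC)(CCCC)CCCC)=C\CC[C@@]1(C)O[C@@H]1COCc1ccc(OC)cc1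
F6 | step 7 | (2S,3S,4E)-4-iodo-7-[(2R,3R)-3-{[(4-methoxybenzyl)oxy]methyl}-2-methyloxiran-2-yl]-1,2-bis[(triethylsilyl)oxy]hept-4-en-3-ol | CC[Si](CC)(CC)OC[C@H](O[Si](CC)(CC)CC)[C@H](O)/C(I)=C\CC[C@@]1(C)O[C@@H]1COCc1ccc(OC)cc1
F0 | step 10 | none | none
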